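**Retrosynthetic overview**
- Feature (chromene numbering): in the benzoylphloroglucinol ring, C8 bears prenyl C1' and C4a bears pyran C4. Each of these carbons lies ortho to a ring oxygen (the C7 oxygen, and O1 on C8a), so both C–C bonds can come from O-to-C [3,3] shifts.
- Key disconnection: C8–C1', C4a–C4 and O1–C2 are opened together. This leads to a benzophenone with a 1,1-dimethylallyl ether on the future C7 oxygen and a 1,1-dimethylpropargyl ether on the future O1 (para to the benzoyl group).
- The third oxygen (future C5–O) carries an acetyl cap during the cascade, so the para hydroxyl is the only O–H beside the allene and the pyran can close only on O1. Ammonolysis removes the cap at the end.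
- The bis-ether comes from 2,4,6-trihydroxybenzophenone by para-selective copper-catalysed propargylation, then palladium-catalysed tert-prenylation of one of the two equivalent ortho hydroxyls.
- Ring order: both benzene rings are bought. The pyran is the only ring made, in the second half of the cascade.

Key step: step 5

Remark: the target has no stereocentre and no double bond that needs a descriptor; 2,4,6-trihydroxybenzophenone 1 is taken as purchasable.

**Step 1**
Reactants: 1 2,4,6-trihydroxybenzophenone; 2 3-chloro-3-methylbut-1-yne
Product: 3 [2,6-dihydroxy-4-(2-methylbut-3-yn-2-yloxy)phenyl](phenyl)methanone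
Conditions: 2 (1.1 equiv), CuCl2·2H2O (1 mol %), DBU (1.3 equiv), MeCN, 0 °C, Ar
Reagents that add atoms: none
Why: Copper-catalysed propargylic etherification (copper acetylide, loss of chloride, phenoxide attack at the tertiary carbon): the limited base ionises the para hydroxyl, which is the most acidic and the only one not hydrogen-bonded to the ketone, while the ortho hydroxyls are chelated and shielded by the benzoyl group, and at 0 °C the new ether cannot yet rearrange.

**Step 2**
Reactants: 4 2-methylbut-3-en-2-ol
Product: 6 isobutyl 2-methylbut-3-en-2-yl carbonate, via lithium 2-methylbut-3-en-2-olate 5 (not isolated)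
Conditions: n-BuLi (1.0 equiv), THF, −78 to 0 °C; i-BuOCOCl (1.05 equiv), 0 °C to rt
Reagents that add atoms: isobutyl chloroformate, CC(C)COC(=O)Cl
Why: O-Acylation of a lithium alkoxide with a chloroformate is the standard way to turn a hindered tertiary allylic alcohol into a mixed carbonate without allylic transposition.

**Step 3**
Reactants: 3 [2,6-dihydroxy-4-(2-methylbut-3-yn-2-yloxy)phenyl](phenyl)methanone; 6 isobutyl 2-methylbut-3-en-2-yl carbonate
Product: 7 [2-hydroxy-6-(2-methylbut-3-en-2-yloxy)-4-(2-methylbut-3-yn-2-yloxy)phenyl](phenyl)methanone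
Conditions: 6 (1.1 equiv), Pd(PPh3)4 (5 mol %), THF, 0 °C, Ar; cold work-up, Et3N-deactivated silica, kept below 25 °C
Reagents that add atoms: none
Why: Tsuji–Trost O-allylation: zerovalent palladium ionises 6 with loss of CO2, the released isobutoxide deprotonates 3, and under kinetic control at 0 °C the phenoxide attacks the more substituted allyl terminus to give the tertiary ether, while the symmetry of 3 allows only one mono-ether and the remaining hydroxyl, then fully chelated, should react much more slowly.

**Step 4**
Reactants: 7 [2-hydroxy-6-(2-methylbut-3-en-2-yloxy)-4-(2-methylbut-3-yn-2-yloxy)phenyl](phenyl)methanone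
Product: 8 2-benzoyl-3-(2-methylbut-3-en-2-yloxy)-5-(2-methylbut-3-yn-2-yloxy)phenyl acetate
Conditions: Ac2O (1.5 equiv), DMAP (10 mol %), pyridine, 0 to 15 °C
Reagents that add atoms: acetic anhydride, CC(=O)OC(C)=O
Why: DMAP-catalysed O-acetylation caps the future C5 oxygen, which is needed because the C7 hydroxyl released in step 5 would compete for the carbonyl hydrogen bond, so that a free C5 hydroxyl could pass its hydrogen to the allene and close the pyran on the wrong oxygen.

**Step 5**
Reactants: 8 2-benzoyl-3-(2-methylbut-3-en-2-yloxy)-5-(2-methylbut-3-yn-2-yloxy)phenyl acetate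
Product: 14 6-benzoyl-7-hydroxy-2,2-dimethyl-8-(3-methylbut-2-enyl)-2H-chromen-5-yl acetate, via prenyl dienone 9 (not isolated), via prenylphenol propargyl ether 10 (not isolated), via allenyl dienone 11 (not isolated), via ortho-allenylphenol 12 (not isolated), via ortho-quinone methide 13 (not isolated)
Conditions: degassed o-xylene (0.02 M), base-washed glass, Ar, 100 °C until 8 is consumed, then 145 °C
Reagents that add atoms: none
Why: Near 100 °C only the tertiary allyl ether should react: an aromatic Claisen [3,3] shift through a chair-like six-membered transition state joins the CH2 terminus of the 1,1-dimethylallyl group to the one hydrogen-bearing carbon ortho to its oxygen (future C8, the other ortho carbon holding the benzoyl group), and dienone 9 enolises to 10, which has a normal prenyl chain and a C7 hydroxyl hydrogen-bonded to the ketone. Near 145 °C the 1,1-dimethylpropargyl ether on the para oxygen makes the propargyl Claisen [3,3] shift to the last hydrogen-bearing ring carbon (C4a–C4 bond), allenyl dienone 11 enolises to 12, a 1,5-hydrogen shift from the para O–H to the central allene carbon gives the (Z)-ortho-quinone methide 13, and a thermal disrotatory oxa-6π electrocyclisation forms O1–C2 and closes the six-membered pyran ring. Both halves are established reaction types, the Claisen rearrangement of aryl 1,1-dimethylallyl ethers to ortho-prenylphenols and the thermal conversion of aryl 1,1-dimethylpropargyl ethers into 2,2-dimethyl-2H-chromenes, run here one after the other in one flask by a temperature step. No stereocentre survives, since the sp3 ring carbons of 9 and 11 are lost on enolisation, and the geometry of 13 is set by the cyclic hydrogen-shift transition state, which places the vinyl group beside the carbonyl oxygen that attacks it. The placement of the two carbon groups depends on a rate gap: the gem-dimethylallyl ether, crowded by the flanking benzoyl group, is expected to rearrange well below the temperature the propargyl ether needs, so C8 is filled before the propargyl group moves, and the bath is raised only once 8 has gone. Closure on O1 (at C8a) rather than on the C5 oxygen is secured by the acetyl cap, which leaves the para hydroxyl as the only O–H next to the allene.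

**Step 6**
Reactants: 14 6-benzoyl-7-hydroxy-2,2-dimethyl-8-(3-methylbut-2-enyl)-2H-chromen-5-yl acetate
Product: 15 [5,7-dihydroxy-2,2-dimethyl-8-(3-methylbut-2-enyl)-2H-chromen-6-yl](phenyl)methanone (target)
Conditions: NH3 (7 M in MeOH), 0 °C to rt, Ar; evaporate
Reagents that add atoms: none
Why: Ammonolysis of an aryl acetate activated by the ortho benzoyl group runs without acid, so the prenyl chain, the chromene double bond and the diaryl ketone should stay untouched.

**Compound list**
1 | 2,4,6-trihydroxybenzophenone | O=C(c1ccccc1)c1c(O)cc(O)cc1O | starting material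
2 | 3-chloro-3-methylbut-1-yne | C#CC(C)(C)Cl | starting material
3 | [2,6-dihydroxy-4-(2-methylbut-3-yn-2-yloxy)phenyl](phenyl)methanone | C#CC(C)(C)Oc1cc(O)c(C(=O)c2ccccc2)c(O)c1 | intermediate
4 | 2-methylbut-3-en-2-ol | C=CC(C)(C)O | starting material
5 | lithium 2-methylbut-3-en-2-olate | [Li+].[O-]C(C)(C)C=C | intermediate (not isolated)
6 | isobutyl 2-methylbut-3-en-2-yl carbonate | C=CC(C)(C)OC(=O)OCC(C)C | intermediate
7 | [2-hydroxy-6-(2-methylbut-3-en-2-yloxy)-4-(2-methylbut-3-yn-2-yloxy)phenyl](phenyl)methanone | C=CC(C)(C)Oc1cc(OC(C)(C)C#C)cc(O)c1C(=O)c1ccccc1 | intermediate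
8 | 2-benzoyl-3-(2-methylbut-3-en-2-yloxy)-5-(2-methylbut-3-yn-2-yloxy)phenyl acetate | C=CC(C)(C)Oc1cc(OC(C)(C)C#C)cc(OC(C)=O)c1C(=O)c1ccccc1 | intermediate
9 | 2-benzoyl-4-(3-methylbut-2-enyl)-5-(2-methylbut-3-yn-2-yloxy)-3-oxocyclohexa-1,5-dien-1-yl acetate (racemic ortho-dienone) | O=C1C(CC=C(C)C)C(OC(C)(C)C#C)=CC(OC(C)=O)=C1C(=O)c1ccccc1 | intermediate (not isolated)
10 | 2-benzoyl-3-hydroxy-4-(3-methylbut-2-enyl)-5-(2-methylbut-3-yn-2-yloxy)phenyl acetate | CC(C)=CCc1c(O)c(C(=O)c2ccccc2)c(OC(C)=O)cc1OC(C)(C)C#C | intermediate (not isolated)
11 | 2-benzoyl-3-hydroxy-4-(3-methylbut-2-enyl)-6-(3-methylbuta-1,2-dienyl)-5-oxocyclohexa-1,3-dien-1-yl acetate (racemic ortho-dienone) | O=C1C(C=C=C(C)C)C(OC(C)=O)=C(C(=O)c2ccccc2)C(O)=C1CC=C(C)C | intermediate (not isolated)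
12 | 2-benzoyl-3,5-dihydroxy-4-(3-methylbut-2-enyl)-6-(3-methylbuta-1,2-dienyl)phenyl acetate | CC(C)=CCc1c(O)c(C(=O)c2ccccc2)c(OC(C)=O)c(C=C=C(C)C)c1O | intermediate (not isolated)
13 | (6Z)-2-benzoyl-3-hydroxy-4-(3-methylbut-2-enyl)-6-(3-methylbut-2-enylidene)-5-oxocyclohexa-1,3-dien-1-yl acetate | O=C1/C(=C\C=C(C)C)C(OC(C)=O)=C(C(=O)c2ccccc2)C(O)=C1CC=C(C)C | intermediate (not isolated)
14 | 6-benzoyl-7-hydroxy-2,2-dimethyl-8-(3-methylbut-2-enyl)-2H-chromen-5-yl acetate | CC(C)=CCc1c(O)c(C(=O)c2ccccc2)c(OC(C)=O)c2c1OC(C)(C)C=C2 | intermediate
15 | [5,7-dihydroxy-2,2-dimethyl-8-(3-methylbut-2-enyl)-2H-chromen-6-yl](phenyl)methanone | CC(C)=CCc1c(O)c(C(=O)c2ccccc2)c(O)c2c1OC(C)(C)C=C2 | target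

**Total step count:** 6
**Longest linear sequence:** 5 (steps 1, 3, 4, 5, 6)

**Steps most likely to fail**

**Step 5.**
What may go wrong:
- Isoprene may be lost from the tertiary allyl ether (retro-ene or trace-acid ionisation) in competition with the [3,3] shift.
- The two rate windows may overlap, so that the propargyl group migrates to the C8 carbon first.
- The prenyl chain may cyclise onto a neighbouring hydroxyl at 145 °C.

Fallback (sets out from 3, comes back at 15): the two C–C bonds are made in separate operations, the pyran first and the prenyl group last by direct C-alkylation. One equivalent of Ac2O in pyridine at 0 °C should convert 3 into 2-benzoyl-3-hydroxy-5-(2-methylbut-3-yn-2-yloxy)phenyl acetate F1. Heating F1 in o-xylene at 140 °C triggers the propargyl Claisen shift, hydrogen shift and oxa-6π closure. The shift is steered to the carbon beside the single chelated hydroxyl, whose hydrogen is tied to the ketone, and should give 6-benzoyl-5-hydroxy-2,2-dimethyl-2H-chromen-7-yl acetate F2. NH3 in MeOH should then release (5,7-dihydroxy-2,2-dimethyl-2H-chromen-6-yl)(phenyl)methanone F3. Prenyl bromide with aqueous KOH at 0 °C is the classical C-prenylation of acylphloroglucinols. On the ring it can alkylate only C8, the one carbon still bearing hydrogen, and leads to 15.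

**Step 3.**
What may go wrong:
- Palladium may re-ionise the tertiary ether, with drift to the linear prenyl ether.
- The electron-rich ring may be allylated at carbon.
- A second etherification may occur.
- The catalyst may engage the propargyl ether.

Fallback (sets out from 1, comes back at 7): the tertiary allyl ether is made by semihydrogenation of a 1,1-dimethylpropargyl ether, so the ortho ether has to be installed before the para one. TIPSCl and imidazole in DMF should silylate only the non-chelated para hydroxyl of 1, giving [2,6-dihydroxy-4-(triisopropylsilyloxy)phenyl](phenyl)methanone F4. Chloride 2 under the conditions of step 1 should etherify one of the two equivalent ortho hydroxyls, giving [2-hydroxy-6-(2-methylbut-3-yn-2-yloxy)-4-(triisopropylsilyloxy)phenyl](phenyl)methanone F5. H2 over Pd/CaCO3 poisoned with Pb(OAc)2, with quinoline in EtOAc, should stop at [2-hydroxy-6-(2-methylbut-3-en-2-yloxy)-4-(triisopropylsilyloxy)phenyl](phenyl)methanone F6. Bu4NF buffered with AcOH at 0 °C should give [2,4-dihydroxy-6-(2-methylbut-3-en-2-yloxy)phenyl](phenyl)methanone F7. A second propargylation with 2 under the conditions of step 1 then gives 7; here one chelated hydroxyl is the only competitor.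

**Step 1.**
What may go wrong:
- Over-alkylation may occur.
- The phloroglucinol anion may be alkylated at a ring carbon.
- An ortho hydroxyl may be etherified.

Fallback (sets out from 1, comes back at 3): phenoxide alkylation is replaced by a Mitsunobu etherification of 1 with 2-methylbut-3-yn-2-ol (PPh3, DIAD, THF–toluene, 0 °C to rt). This reaction is known for this tertiary propargylic alcohol with phenols. No free phenoxide is present, so ring carbon is not attacked, and chelated hydroxyls are inert under these conditions. This detour makes no compound outside the list (F0).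

**Further compounds**
F1 | step 5 | 2-benzoyl-3-hydroxy-5-(2-methylbut-3-yn-2-yloxy)phenyl acetate | CC(=O)Oc1cc(OC(C)(C)C#C)cc(O)c1C(=O)c1ccccc1
F2 | step 5 | 6-benzoyl-5-hydroxy-2,2-dimethyl-2H-chromen-7-yl acetate | CC(=O)Oc1cc2OC(C)(C)C=Cc2c(O)c1C(=O)c1ccccc1
F3 | step 5 | (5,7-dihydroxy-2,2-dimethyl-2H-chromen-6-yl)(phenyl)methanone | Oc1cc2OC(C)(C)C=Cc2c(O)c1C(=O)c1ccccc1
F4 | step 3 | [2,6-dihydroxy-4-(triisopropylsilyloxy)phenyl](phenyl)methanone | CC(C)[Si](Oc1cc(O)c(C(=O)c2ccccc2)c(O)c1)(C(C)C)C(C)C
F5 | step 3 | [2-hydroxy-6-(2-methylbut-3-yn-2-yloxy)-4-(triisopropylsilyloxy)phenyl](phenyl)methanone | C#CC(C)(C)Oc1cc(O[Si](C(C)C)(C(C)C)C(C)C)cc(O)c1C(=O)c1ccccc1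
F6 | step 3 | [2-hydroxy-6-(2-methylbut-3-en-2-yloxy)-4-(triisopropylsilyloxy)phenyl](phenyl)methanone | C=CC(C)(C)Oc1cc(O[Si](C(C)C)(C(C)C)C(C)C)cc(O)c1C(=O)c1ccccc1
F7 | step 3 | [2,4-dihydroxy-6-(2-methylbut-3-en-2-yloxy)phenyl](phenyl)methanone | C=CC(C)(C)Oc1cc(O)cc(O)c1C(=O)c1ccccc1
F0 | step 1 | none | none
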